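**Plan**

- Labels: unit 1 is the 5-hydroxy-7-methoxy-2-(4-methoxyphenyl)chromone half (benzo ring A, pyranone ring C, anisyl ring B). Unit 2 is the apigenin half (benzo ring D, pyranone ring E, phenol ring F). Flavone numbering is used in each.
- Enabling feature: C3 of ring C is bonded to C6 of ring D, a carbon whose two ortho neighbours (C5, C7) and para position (C8a) all carry oxygen, and the adjacent C2 carries the p-anisyl ring B. Ring C is therefore a 2-arylated isoflavone core, open to a β-to-α shift of the best migrating aryl group away from a carbon that ring B can stabilise as a cation.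
- Cuts, in retrosynthetic order: four O-protecting groups; ring E at O1–C2, C2–C3 and C4–C4a of unit 2; ring C at O1–C2 of unit 1 together with the C3(unit 1)–C6(unit 2) bond; the enone back to a propargylic alcohol, cut at its alkyne–carbinol bond; the diaryl ketone at its ring B–carbonyl bond.
- Forward: rings A, B, D and F are bought as benzenoid pieces. The ring D aldehyde and the ring B Grignard reagent give the diaryl ketone, the ring A acetylide is added, and rearrangement gives the β,β-diaryl enone. Ring C closes in step 9, ring E in steps 11–13, and one Lewis acid step unmasks the four phenols.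
- Stereochemistry: the target has no stereocentre. The racemic carbinol centres, the alkene geometry and the α-centre of the ketal met on the way are all erased.

Key step: step 9

Assumption: the target string fixes no configuration for the hindered C3(unit 1)–C6(unit 2) axis, so the axis is not controlled (racemic material if it proves configurationally stable).

**Route**

Step 1
Reactants: 1 3,5-dibenzyloxyphenol
Product: 3 2,6-bis(benzyloxy)-4-hydroxybenzaldehyde, via aryl iminium chloride 2 (not isolated)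
Conditions: POCl3 (1.5 equiv), DMF, 0 °C to rt; then ice-water
Reagents that add atoms: N,N-dimethylformamide, CN(C)C=O (formyl carbon; its nitrogen stands only in intermediate 2); water, O (carbonyl oxygen); phosphoryl chloride, O=P(Cl)(Cl)Cl (chloride of intermediate 2 only)
Why: Vilsmeier–Haack formylation of this phloroglucinol-type phenol should go mainly para to the free hydroxyl, as it does with 3,5-dimethoxyphenol, and the chelated, less polar ortho isomer is removed by chromatography.

Step 2
Reactants: 3 2,6-bis(benzyloxy)-4-hydroxybenzaldehyde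
Product: 4 2,6-bis(benzyloxy)-4-(triisopropylsilyloxy)benzaldehyde
Conditions: TIPSCl, imidazole, DMF, rt
Reagents that add atoms: chlorotriisopropylsilane, CC(C)[Si](Cl)(C(C)C)C(C)C
Why: Routine imidazole-promoted silylation of an acidic phenol gives a bulky aryl silyl ether that tolerates the organometallic, oxidising and acidic steps ahead and is the only ring D ether that fluoride removes.

Step 3
Reactants: 4 2,6-bis(benzyloxy)-4-(triisopropylsilyloxy)benzaldehyde; 5 4-methoxyphenylmagnesium bromide
Product: 6 (±)-[2,6-bis(benzyloxy)-4-(triisopropylsilyloxy)phenyl](4-methoxyphenyl)methanol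
Conditions: THF, 0 °C; neutral aqueous work-up
Reagents that add atoms: 4-methoxyphenylmagnesium bromide 5, COc1ccc([Mg]Br)cc1
Why: Grignard 1,2-addition to an aldehyde that has no α-hydrogen; the carbinol centre forms as a racemate and is erased in step 4.

Step 4
Reactants: 6 (±)-[2,6-bis(benzyloxy)-4-(triisopropylsilyloxy)phenyl](4-methoxyphenyl)methanol
Product: 7 [2,6-bis(benzyloxy)-4-(triisopropylsilyloxy)phenyl](4-methoxyphenyl)methanone
Conditions: MnO2 (excess), CH2Cl2, rt
Reagents that add atoms: none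
Why: MnO2 oxidation of a doubly benzylic alcohol runs under neutral conditions and so avoids ionisation of the very electron-rich carbinol.

Step 5
Reactants: 8 2-hydroxy-4,6-dimethoxybenzaldehyde
Product: 9 2,4-dimethoxy-6-(methoxymethoxy)benzaldehyde
Conditions: MOMCl, i-Pr2NEt, CH2Cl2, 0 °C to rt
Reagents that add atoms: chloromethyl methyl ether, COCCl
Why: O-Alkylation of the phenol with an α-chloro ether (acetal protection) masks the future O1 of unit 1 with a group that survives base and acetylide chemistry and falls off under the acid of step 9.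

Step 6
Reactants: 9 2,4-dimethoxy-6-(methoxymethoxy)benzaldehyde
Product: 10 2-ethynyl-1,5-dimethoxy-3-(methoxymethoxy)benzene
Conditions: dimethyl (1-diazo-2-oxopropyl)phosphonate, K2CO3, MeOH, rt
Reagents that add atoms: dimethyl (1-diazo-2-oxopropyl)phosphonate, COP(=O)(OC)C(=[N+]=[N-])C(C)=O
Why: Seyferth–Gilbert homologation in the Ohira–Bestmann form converts non-enolisable aryl aldehydes into terminal alkynes under mild carbonate conditions that leave the acetal untouched.

Step 7
Reactants: 10 2-ethynyl-1,5-dimethoxy-3-(methoxymethoxy)benzene; 7 [2,6-bis(benzyloxy)-4-(triisopropylsilyloxy)phenyl](4-methoxyphenyl)methanone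
Product: 12 (±)-1-[2,6-bis(benzyloxy)-4-(triisopropylsilyloxy)phenyl]-3-[2,4-dimethoxy-6-(methoxymethoxy)phenyl]-1-(4-methoxyphenyl)prop-2-yn-1-ol, via lithium arylacetylide 11 (not isolated)
Conditions: n-BuLi, THF, −78 °C; then 7, −78 °C to rt
Reagents that add atoms: n-butyllithium, [Li]CCCC (lithium stands only in intermediate 11)
Why: 1,2-Addition of a lithium acetylide, the slimmest carbon nucleophile, to a non-enolisable benzophenone is the standard entry to 1,1-diarylpropargylic alcohols; the new centre is racemic and vanishes in step 8.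

Step 8
Reactants: 12 (±)-1-[2,6-bis(benzyloxy)-4-(triisopropylsilyloxy)phenyl]-3-[2,4-dimethoxy-6-(methoxymethoxy)phenyl]-1-(4-methoxyphenyl)prop-2-yn-1-ol
Product: 13 (E)-3-[2,6-bis(benzyloxy)-4-(triisopropylsilyloxy)phenyl]-1-[2,4-dimethoxy-6-(methoxymethoxy)phenyl]-3-(4-methoxyphenyl)prop-2-en-1-one (any Z isomer is carried along)
Conditions: Ph3PAuNTf2 (2 mol %), MeOH (1 equiv), toluene, rt to 50 °C
Reagents that add atoms: none
Why: Meyer–Schuster rearrangement, for which 1,1,3-triarylpropargylic alcohols are the classical substrates, is run with a cationic gold catalyst at near-neutral pH so that acetal and silyl ether stay on, the Rupe path is closed for lack of a β-hydrogen, and electron-rich ring A steers the oxygen to the alkyne carbon it carries.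

Step 9
Reactants: 13 (E)-3-[2,6-bis(benzyloxy)-4-(triisopropylsilyloxy)phenyl]-1-[2,4-dimethoxy-6-(methoxymethoxy)phenyl]-3-(4-methoxyphenyl)prop-2-en-1-one
Product: 15 3-[2,6-bis(benzyloxy)-4-(triisopropylsilyloxy)phenyl]-5,7-dimethoxy-2-(4-methoxyphenyl)chromen-4-one, via racemic dimethyl ketal 14 (not isolated)
Conditions: Tl(NO3)3·3H2O (1.05 equiv), MeOH–HC(OMe)3, −20 °C to rt; then 3 M aq HCl added to the same flask, 55 °C
Reagents that add atoms: methanol, CO (its methoxy groups stand only in intermediate 14 and leave again on ring closure)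
Why: Proposed new method: trivalent thallium should bond to the α-carbon of the donor-substituted alkene while methanol caps the doubly benzylic β-carbon, after which ring D bridges both carbons in a spiro-cyclohexadienyl cation and ends up on the α-carbon as the weak C–Tl bond ionises and monovalent thallium leaves, so that the crowded C3(unit 1)–C6(unit 2) bond is made intramolecularly and the remaining anisyl- and methoxy-stabilised cation is caught by methanol as ketal 14. The closest known reaction types are the Tl(NO3)3 or trivalent-iodine rearrangement of 2'-oxygenated chalcones to isoflavone precursors and the oxidative aryl shift of 1,1-diarylalkenes to deoxybenzoins, and the β,β-diaryl enone 13 combines the two substrate classes without having been shown in this role. Once HCl has taken off the methoxymethyl group, the ring A phenol adds to the oxocarbenium ion re-formed at the ketal carbon (6-exo-trig, O1–C2), and loss of the second methanol makes ring C a pyranone. No stereocentre results, because the alkene geometry disappears on thallation and the α-centre of 14 returns to sp2. The step needs migration of ring D and not of ring B, which the substrate secures through three oxygen donors ortho, ortho and para to the migrating carbon against a single one in ring B, through strain relief when the 2,6-disubstituted ring leaves the fully substituted carbon, and through ring B being the group that can lie in plane with the cation at the future C2. It also needs the alkene to be oxidised before ring D, which is favoured by the low temperature, by barely more than one equivalent of oxidant and by the silyloxy group being a weaker donor than an alkoxy group, while HC(OMe)3 removes water so that the ketal forms and not the cleavage-prone free diketone.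

Step 10
Reactants: 15 3-[2,6-bis(benzyloxy)-4-(triisopropylsilyloxy)phenyl]-5,7-dimethoxy-2-(4-methoxyphenyl)chromen-4-one
Product: 16 3-[2,6-bis(benzyloxy)-4-hydroxyphenyl]-5,7-dimethoxy-2-(4-methoxyphenyl)chromen-4-one
Conditions: Bu4NF, AcOH, THF, 0 °C
Reagents that add atoms: none
Why: Fluoride cleavage of an aryl silyl ether is fast and selective, and acetic acid buffers the phenoxide so that the chromone is not exposed to base.

Step 11
Reactants: 16 3-[2,6-bis(benzyloxy)-4-hydroxyphenyl]-5,7-dimethoxy-2-(4-methoxyphenyl)chromen-4-one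
Product: 17 3-[3-acetyl-2,6-bis(benzyloxy)-4-hydroxyphenyl]-5,7-dimethoxy-2-(4-methoxyphenyl)chromen-4-one
Conditions: Ac2O (2 equiv), BF3·OEt2 (3 equiv), CH2Cl2, 0 °C to 40 °C; then H2O
Reagents that add atoms: acetic anhydride, CC(=O)OC(C)=O
Why: Friedel–Crafts acetylation (O-acetylation followed by Fries shift) of a phloroglucinol monophenol goes ortho to the free hydroxyl under chelation by boron; the two open positions of ring D are equivalent, and rings A and B are deactivated by the Lewis-acid-bound chromone carbonyl.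

Step 12
Reactants: 17 3-[3-acetyl-2,6-bis(benzyloxy)-4-hydroxyphenyl]-5,7-dimethoxy-2-(4-methoxyphenyl)chromen-4-one; 18 4-(benzyloxy)benzoyl chloride
Product: 20 1-{2,4-bis(benzyloxy)-3-[5,7-dimethoxy-2-(4-methoxyphenyl)-4-oxochromen-3-yl]-6-hydroxyphenyl}-3-[4-(benzyloxy)phenyl]propane-1,3-dione, via dilithium enolate phenoxide 19 (not isolated)
Conditions: LiN(SiMe3)2 (4 equiv), THF, −78 to −10 °C; then 18, −78 °C to rt; dilute HCl
Reagents that add atoms: 4-(benzyloxy)benzoyl chloride 18, O=C(Cl)c1ccc(OCc2ccccc2)cc1; LiN(SiMe3)2, [Li]N([Si](C)(C)C)[Si](C)(C)C (lithium stands only in intermediate 19)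
Why: Claisen-type aroylation of the enolate of an o-hydroxyacetophenone, the one-flask form of the Baker–Venkataraman sequence, gives the 1,3-diketone whether the acid chloride first meets carbon or the phenoxide oxygen, since excess base transfers an O-bound aroyl group to carbon.

Step 13
Reactants: 20 1-{2,4-bis(benzyloxy)-3-[5,7-dimethoxy-2-(4-methoxyphenyl)-4-oxochromen-3-yl]-6-hydroxyphenyl}-3-[4-(benzyloxy)phenyl]propane-1,3-dione
Product: 21 5,7-bis(benzyloxy)-2-[4-(benzyloxy)phenyl]-6-[5,7-dimethoxy-2-(4-methoxyphenyl)-4-oxochromen-3-yl]chromen-4-one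
Conditions: p-TsOH·H2O (cat.), toluene, 80 °C
Reagents that add atoms: none
Why: Acid-catalysed cyclodehydration of an o-hydroxyaryl 1,3-diketone (6-exo-trig addition of the phenol to the aroyl carbonyl, then loss of water) is the standard flavone closure, and only one phenol is free, so ring E can form only with the 6-linkage.

Step 14
Reactants: 21 5,7-bis(benzyloxy)-2-[4-(benzyloxy)phenyl]-6-[5,7-dimethoxy-2-(4-methoxyphenyl)-4-oxochromen-3-yl]chromen-4-one
Product: 22 5,7-dihydroxy-6-[5-hydroxy-7-methoxy-2-(4-methoxyphenyl)-4-oxochromen-3-yl]-2-(4-hydroxyphenyl)chromen-4-one (CNP0273448.0)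
Conditions: BCl3 (excess), C6HMe5, CH2Cl2, −78 °C to rt; then H2O
Reagents that add atoms: none
Why: BCl3 with pentamethylbenzene as benzyl cation trap cleaves aryl benzyl ethers at low temperature, and on warming chelation to the C4 carbonyl of unit 1 directs it to the peri 5-methoxy group alone, leaving the non-chelated 7- and 4'-methyl ethers.

**Compound list**

1 | 3,5-dibenzyloxyphenol | Oc1cc(OCc2ccccc2)cc(OCc2ccccc2)c1 | starting material
2 | N-{[2,6-bis(benzyloxy)-4-hydroxyphenyl]methylidene}-N-methylmethanaminium chloride | C[N+](C)=Cc1c(OCc2ccccc2)cc(O)cc1OCc1ccccc1.[Cl-] | intermediate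
3 | 2,6-bis(benzyloxy)-4-hydroxybenzaldehyde | O=Cc1c(OCc2ccccc2)cc(O)cc1OCc1ccccc1 | intermediate
4 | 2,6-bis(benzyloxy)-4-(triisopropylsilyloxy)benzaldehyde | O=Cc1c(OCc2ccccc2)cc(O[Si](C(C)C)(C(C)C)C(C)C)cc1OCc1ccccc1 | intermediate
5 | 4-methoxyphenylmagnesium bromide | COc1ccc([Mg]Br)cc1 | starting material
6 | (±)-[2,6-bis(benzyloxy)-4-(triisopropylsilyloxy)phenyl](4-methoxyphenyl)methanol | COc1ccc(C(O)c2c(OCc3ccccc3)cc(O[Si](C(C)C)(C(C)C)C(C)C)cc2OCc2ccccc2)cc1 | intermediate
7 | [2,6-bis(benzyloxy)-4-(triisopropylsilyloxy)phenyl](4-methoxyphenyl)methanone | COc1ccc(C(=O)c2c(OCc3ccccc3)cc(O[Si](C(C)C)(C(C)C)C(C)C)cc2OCc2ccccc2)cc1 | intermediate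
8 | 2-hydroxy-4,6-dimethoxybenzaldehyde | COc1cc(O)c(C=O)c(OC)c1 | starting material
9 | 2,4-dimethoxy-6-(methoxymethoxy)benzaldehyde | COCOc1cc(OC)cc(OC)c1C=O | intermediate
10 | 2-ethynyl-1,5-dimethoxy-3-(methoxymethoxy)benzene | COCOc1cc(OC)cc(OC)c1C#C | intermediate
11 | lithium [2,4-dimethoxy-6-(methoxymethoxy)phenyl]acetylide | COCOc1cc(OC)cc(OC)c1C#C[Li] | intermediate
12 | (±)-1-[2,6-bis(benzyloxy)-4-(triisopropylsilyloxy)phenyl]-3-[2,4-dimethoxy-6-(methoxymethoxy)phenyl]-1-(4-methoxyphenyl)prop-2-yn-1-ol | COCOc1cc(OC)cc(OC)c1C#CC(O)(c1ccc(OC)cc1)c1c(OCc2ccccc2)cc(O[Si](C(C)C)(C(C)C)C(C)C)cc1OCc1ccccc1 | intermediate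
13 | (E)-3-[2,6-bis(benzyloxy)-4-(triisopropylsilyloxy)phenyl]-1-[2,4-dimethoxy-6-(methoxymethoxy)phenyl]-3-(4-methoxyphenyl)prop-2-en-1-one | COCOc1cc(OC)cc(OC)c1C(=O)/C=C(\c1ccc(OC)cc1)c1c(OCc2ccccc2)cc(O[Si](C(C)C)(C(C)C)C(C)C)cc1OCc1ccccc1 | intermediate
14 | (±)-2-[2,6-bis(benzyloxy)-4-(triisopropylsilyloxy)phenyl]-1-[2,4-dimethoxy-6-(methoxymethoxy)phenyl]-3,3-dimethoxy-3-(4-methoxyphenyl)propan-1-one | COCOc1cc(OC)cc(OC)c1C(=O)C(c1c(OCc2ccccc2)cc(O[Si](C(C)C)(C(C)C)C(C)C)cc1OCc1ccccc1)C(OC)(OC)c1ccc(OC)cc1 | intermediate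
15 | 3-[2,6-bis(benzyloxy)-4-(triisopropylsilyloxy)phenyl]-5,7-dimethoxy-2-(4-methoxyphenyl)chromen-4-one | COc1ccc(-c2oc3cc(OC)cc(OC)c3c(=O)c2-c2c(OCc3ccccc3)cc(O[Si](C(C)C)(C(C)C)C(C)C)cc2OCc2ccccc2)cc1 | intermediate
16 | 3-[2,6-bis(benzyloxy)-4-hydroxyphenyl]-5,7-dimethoxy-2-(4-methoxyphenyl)chromen-4-one | COc1ccc(-c2oc3cc(OC)cc(OC)c3c(=O)c2-c2c(OCc3ccccc3)cc(O)cc2OCc2ccccc2)cc1 | intermediate
17 | 3-[3-acetyl-2,6-bis(benzyloxy)-4-hydroxyphenyl]-5,7-dimethoxy-2-(4-methoxyphenyl)chromen-4-one | COc1ccc(-c2oc3cc(OC)cc(OC)c3c(=O)c2-c2c(OCc3ccccc3)cc(O)c(C(C)=O)c2OCc2ccccc2)cc1 | intermediate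
18 | 4-(benzyloxy)benzoyl chloride | O=C(Cl)c1ccc(OCc2ccccc2)cc1 | starting material
19 | dilithium enolate phenoxide of 17 | COc1ccc(-c2oc3cc(OC)cc(OC)c3c(=O)c2-c2c(OCc3ccccc3)cc(O[Li])c(C(=C)O[Li])c2OCc2ccccc2)cc1 | intermediate
20 | 1-{2,4-bis(benzyloxy)-3-[5,7-dimethoxy-2-(4-methoxyphenyl)-4-oxochromen-3-yl]-6-hydroxyphenyl}-3-[4-(benzyloxy)phenyl]propane-1,3-dione | COc1ccc(-c2oc3cc(OC)cc(OC)c3c(=O)c2-c2c(OCc3ccccc3)cc(O)c(C(=O)CC(=O)c3ccc(OCc4ccccc4)cc3)c2OCc2ccccc2)cc1 | intermediate
21 | 5,7-bis(benzyloxy)-2-[4-(benzyloxy)phenyl]-6-[5,7-dimethoxy-2-(4-methoxyphenyl)-4-oxochromen-3-yl]chromen-4-one | COc1ccc(-c2oc3cc(OC)cc(OC)c3c(=O)c2-c2c(OCc3ccccc3)cc3oc(-c4ccc(OCc5ccccc5)cc4)cc(=O)c3c2OCc2ccccc2)cc1 | intermediate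
22 | 5,7-dihydroxy-6-[5-hydroxy-7-methoxy-2-(4-methoxyphenyl)-4-oxochromen-3-yl]-2-(4-hydroxyphenyl)chromen-4-one (CNP0273448.0) | COc1ccc(-c2oc3cc(OC)cc(O)c3c(=O)c2-c2c(O)cc3oc(-c4ccc(O)cc4)cc(=O)c3c2O)cc1 | target

**Step count**

Total step count: 14. Longest linear sequence: 12 (steps 1–4 and 7–14); steps 5 and 6 form the ring A branch.

**Steps most likely to fail**

1. Step 9. The oxidant may attack ring D (ring oxidation, nitration or thallation) faster than the alkene, the wrong aryl group may migrate, or early loss of the acetal may let the phenol add to the enone before the shift.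
   - The fallback sets out from 1 and comes back at 15. It forms the C3–C6 bond by cross-coupling on a finished ring C.
   - Low-temperature bromination of 1 with NBS para to the hydroxyl should give 3,5-bis(benzyloxy)-4-bromophenol F1, and TIPSCl with imidazole should give [3,5-bis(benzyloxy)-4-bromophenoxy]triisopropylsilane F2.
   - Bromine–lithium exchange with n-BuLi at −78 °C should give [2,6-bis(benzyloxy)-4-(triisopropylsilyloxy)phenyl]lithium F3, which ZnCl2 turns into [2,6-bis(benzyloxy)-4-(triisopropylsilyloxy)phenyl]zinc chloride F4.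
   - Commercial 5,7-dimethoxy-2-(4-methoxyphenyl)chromen-4-one is deprotonated at C3 with LiN(i-Pr)2 to 3-lithio-5,7-dimethoxy-2-(4-methoxyphenyl)chromen-4-one F5. Quenching with iodine gives 3-iodo-5,7-dimethoxy-2-(4-methoxyphenyl)chromen-4-one F6.
   - Negishi coupling of F4 with F6 (Pd2(dba)3, SPhos, THF, 60 °C) should give 15.

2. Step 11. The Lewis acid may cause loss or carbon-migration of benzyl groups, or the reaction may stop at the O-acetate stage.
   - The fallback sets out from 16 and comes back at 21. It bypasses steps 12 and 13 and avoids Lewis acids altogether.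
   - One equivalent of NIS in MeCN at −20 °C should iodinate ring D ortho to the phenol and give 3-[2,6-bis(benzyloxy)-4-hydroxy-3-iodophenyl]-5,7-dimethoxy-2-(4-methoxyphenyl)chromen-4-one F7.
   - Carbonylative Sonogashira coupling follows with commercial 1-(benzyloxy)-4-ethynylbenzene (PdCl2(PPh3)2, CO at 1 atm, Et2NH, 60 °C). It should pass through 1-{2,4-bis(benzyloxy)-3-[5,7-dimethoxy-2-(4-methoxyphenyl)-4-oxochromen-3-yl]-6-hydroxyphenyl}-3-[4-(benzyloxy)phenyl]prop-2-yn-1-one F8.
   - Under the amine conditions F8 closes in the 6-endo sense to 21.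

3. Step 7. Addition to the hindered, donor-deactivated carbonyl group may be slow or reversible.
   - The fallback sets out from 4 and acetylide 11 and comes back at 12. It changes the order in which the three groups reach the carbinol carbon.
   - Acetylide 11 is added to the far more reactive aldehyde 4 to give (±)-1-[2,6-bis(benzyloxy)-4-(triisopropylsilyloxy)phenyl]-3-[2,4-dimethoxy-6-(methoxymethoxy)phenyl]prop-2-yn-1-ol F9.
   - MnO2 in CH2Cl2 oxidises F9 to 1-[2,6-bis(benzyloxy)-4-(triisopropylsilyloxy)phenyl]-3-[2,4-dimethoxy-6-(methoxymethoxy)phenyl]prop-2-yn-1-one F10.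
   - Grignard reagent 5, premixed with anhydrous CeCl3 in THF at −78 °C to favour 1,2- over 1,4-addition, should add to the more electrophilic alkynone carbonyl to give 12.

**Further compounds**

F1 | step 9 | 3,5-bis(benzyloxy)-4-bromophenol | Oc1cc(OCc2ccccc2)c(Br)c(OCc2ccccc2)c1
F2 | step 9 | [3,5-bis(benzyloxy)-4-bromophenoxy]triisopropylsilane | CC(C)[Si](Oc1cc(OCc2ccccc2)c(Br)c(OCc2ccccc2)c1)(C(C)C)C(C)C
F3 | step 9 | [2,6-bis(benzyloxy)-4-(triisopropylsilyloxy)phenyl]lithium | [Li]c1c(OCc2ccccc2)cc(O[Si](C(C)C)(C(C)C)C(C)C)cc1OCc1ccccc1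
F4 | step 9 | [2,6-bis(benzyloxy)-4-(triisopropylsilyloxy)phenyl]zinc chloride | Cl[Zn]c1c(OCc2ccccc2)cc(O[Si](C(C)C)(C(C)C)C(C)C)cc1OCc1ccccc1
F5 | step 9 | 3-lithio-5,7-dimethoxy-2-(4-methoxyphenyl)chromen-4-one | COc1ccc(-c2oc3cc(OC)cc(OC)c3c(=O)c2[Li])cc1
F6 | step 9 | 3-iodo-5,7-dimethoxy-2-(4-methoxyphenyl)chromen-4-one | COc1ccc(-c2oc3cc(OC)cc(OC)c3c(=O)c2I)cc1
F7 | step 11 | 3-[2,6-bis(benzyloxy)-4-hydroxy-3-iodophenyl]-5,7-dimethoxy-2-(4-methoxyphenyl)chromen-4-one | COc1ccc(-c2oc3cc(OC)cc(OC)c3c(=O)c2-c2c(OCc3ccccc3)cc(O)c(I)c2OCc2ccccc2)cc1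
F8 | step 11 | 1-{2,4-bis(benzyloxy)-3-[5,7-dimethoxy-2-(4-methoxyphenyl)-4-oxochromen-3-yl]-6-hydroxyphenyl}-3-[4-(benzyloxy)phenyl]prop-2-yn-1-one | COc1ccc(-c2oc3cc(OC)cc(OC)c3c(=O)c2-c2c(OCc3ccccc3)cc(O)c(C(=O)C#Cc3ccc(OCc4ccccc4)cc3)c2OCc2ccccc2)cc1
F9 | step 7 | (±)-1-[2,6-bis(benzyloxy)-4-(triisopropylsilyloxy)phenyl]-3-[2,4-dimethoxy-6-(methoxymethoxy)phenyl]prop-2-yn-1-ol | COCOc1cc(OC)cc(OC)c1C#CC(O)c1c(OCc2ccccc2)cc(O[Si](C(C)C)(C(C)C)C(C)C)cc1OCc1ccccc1
F10 | step 7 | 1-[2,6-bis(benzyloxy)-4-(triisopropylsilyloxy)phenyl]-3-[2,4-dimethoxy-6-(methoxymethoxy)phenyl]prop-2-yn-1-one | COCOc1cc(OC)cc(OC)c1C#CC(=O)c1c(OCc2ccccc2)cc(O[Si](C(C)C)(C(C)C)C(C)C)cc1OCc1ccccc1
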